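**Retrosynthetic overview**
- Target 10 ⇐ acid 7 by allylic C7–H acetoxylation (C7–O bond; the 7α centre is set by the decalin).
- 7 ⇐ 6 ⇐ 4: ester hydrolysis, and the exocyclic C8=C17 alkene from the equatorial 8α tertiary alcohol.
- 4 ⇐ 1 + 2: the C11–C12 bond by anodic mixed Kolbe coupling; each partner loses its carboxyl carbon as CO2.
- Rings: none is built. Rings A and B with C5, C9 and C10 come from (+)-sclareolide 1, whose lactone ring is opened; C13 comes from 2.

Assumption: the target is read as (13R)-7α-acetoxylabd-8(17)-en-15-oic acid (5S,7R,9R,10S,13R), and 1 and 2 are bought as single enantiomers.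

**Step 1**
Reactants: 1 (+)-sclareolide; 2 methyl hydrogen (R)-3-methylglutarate
Product: 4 methyl (13R)-8α-hydroxylabdan-15-oate, via potassium 8α-hydroxy-13,14,15,16-tetranorlabdan-12-oate 3 (not isolated)
Conditions: KOH (1.0 equiv), MeOH–H2O 20:1, 65 °C, 2 h; cool to 20 °C, add 2 (3.0 equiv); Pt anode, Pt cathode, undivided cell, 0.15 A cm−2, 15–25 °C, about 1.3 F per mol of total acid
Reagents that add atoms: none
Why: Saponification followed by mixed Kolbe electrolysis: both carboxylates are oxidised at Pt to primary radicals (C11 of 3, C12 of 2) that couple after loss of CO2, the threefold excess of 2 steering the C11 radical into the cross product; no stereocentre is formed or touched (C9 and C13 are next to, not at, the radical carbons), and the base is regenerated at the cathode.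

**Step 2**
Reactants: 4 methyl (13R)-8α-hydroxylabdan-15-oate
Product: 6 methyl (13R)-labd-8(17)-en-15-oate, via 8α-chlorosulfite ester 5 (not isolated)
Conditions: SOCl2 (2 equiv), pyridine (8 equiv), CH2Cl2, −78 °C, 1 h; chromatography on AgNO3-impregnated silica
Reagents that add atoms: none
Why: E2 dehydration: the 8α oxygen is equatorial, so in 5 no ring hydrogen is anti-periplanar to the C8–O bond and pyridine removes a hydrogen of the freely rotating C17 methyl, giving the exocyclic alkene as the kinetic product with no stereocentre affected.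

**Step 3**
Reactants: 6 methyl (13R)-labd-8(17)-en-15-oate
Product: 7 (13R)-labd-8(17)-en-15-oic acid
Conditions: LiOH·H2O (5 equiv), THF–MeOH–H2O 3:1:1, 40 °C; then 1 M HCl
Reagents that add atoms: lithium hydroxide, [Li+].[OH-]
Why: Saponification of an unhindered methyl ester; nothing else in 6 is base-sensitive and C13, β to the carboxyl, cannot epimerise.

**Step 4**
Reactants: 7 (13R)-labd-8(17)-en-15-oic acid
Product: 10 (13R)-7α-acetoxylabd-8(17)-en-15-oic acid (target), via C17 allylseleninate 8 (not isolated), via C7 selenium ester 9 (not isolated)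
Conditions: SeO2 (10 mol %), PhI(OAc)2 (1.3 equiv), AcOH–CH2Cl2 1:1, 25 °C, dark, 16 h
Reagents that add atoms: (diacetoxyiodo)benzene, CC(=O)OI(OC(C)=O)c1ccccc1; acetic acid, CC(=O)O (acetate pool that exchanges with the acetate ligands)
Why: Proposed new method: a SeO2-catalysed ene/[2,3] allylic C–H acetoxylation turned over by PhI(OAc)2 — the tetravalent selenium electrophile O=Se(OAc)2 (from SeO2 and AcOH) bonds to C17 of the exocyclic alkene while taking the axial 7α hydrogen (ene step) to give 8, whose [2,3]-sigmatropic shift restores C8=C17 and delivers oxygen to C7 on the axial α face, away from the axial 10β-methyl (this sets C7 as R), giving the divalent selenium ester 9; PhI(OAc)2 re-oxidises selenium in 9, and acyl transfer from selenium to the C7 oxygen releases the acetate 10 and O=Se(OAc)2, so the alcohol is never free and cannot go on to the enone; closest known reaction types are the Riley oxidation run catalytically with t-BuOOH and the stoichiometric SeO2/AcOH–Ac2O allylic acetoxylation, and the 7α outcome is the one expected from SeO2 oxidations of labd-8(17)-enes.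

**Compound list**
1 | (+)-sclareolide, (3aR,5aS,9aS,9bR)-3a,6,6,9a-tetramethyldecahydronaphtho[2,1-b]furan-2(1H)-one | C[C@@]12CC[C@H]3C(C)(C)CCC[C@]3(C)[C@H]1CC(=O)O2 | starting material
2 | methyl hydrogen (R)-3-methylglutarate, (3R)-5-methoxy-3-methyl-5-oxopentanoic acid | OC(=O)C[C@@H](C)CC(=O)OC | starting material
3 | potassium 8α-hydroxy-13,14,15,16-tetranorlabdan-12-oate, potassium 2-[(1R,2R,4aS,8aS)-2-hydroxy-2,5,5,8a-tetramethyldecahydronaphthalen-1-yl]acetate | C[C@@]1(O)CC[C@H]2C(C)(C)CCC[C@]2(C)[C@H]1CC(=O)[O-].[K+] | intermediate (not isolated)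
4 | methyl (13R)-8α-hydroxylabdan-15-oate (5S,8R,9R,10S,13R; trans-decalin, equatorial 8α-OH, 8β-methyl, 9β side chain) | C[C@@]1(O)CC[C@H]2C(C)(C)CCC[C@]2(C)[C@H]1CC[C@@H](C)CC(=O)OC | intermediate
5 | 8α-chlorosulfite ester of 4 | C[C@@]1(OS(Cl)=O)CC[C@H]2C(C)(C)CCC[C@]2(C)[C@H]1CC[C@@H](C)CC(=O)OC | intermediate (not isolated)
6 | methyl (13R)-labd-8(17)-en-15-oate (5S,9S,10S,13R) | C=C1CC[C@H]2C(C)(C)CCC[C@]2(C)[C@H]1CC[C@@H](C)CC(=O)OC | intermediate
7 | (13R)-labd-8(17)-en-15-oic acid (5S,9S,10S,13R) | C=C1CC[C@H]2C(C)(C)CCC[C@]2(C)[C@H]1CC[C@@H](C)CC(=O)O | intermediate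
8 | C17 allylseleninate, (13R)-17-[(acetyloxy)seleninyl]labd-7-en-15-oic acid | CC(=O)O[Se](=O)CC1=CC[C@H]2C(C)(C)CCC[C@]2(C)[C@H]1CC[C@@H](C)CC(=O)O | intermediate (not isolated)
9 | C7 selenium ester, (13R)-7α-{[(acetyloxy)selanyl]oxy}labd-8(17)-en-15-oic acid | C=C1[C@H](O[Se]OC(C)=O)C[C@H]2C(C)(C)CCC[C@]2(C)[C@H]1CC[C@@H](C)CC(=O)O | intermediate (not isolated)
10 | (13R)-7α-acetoxylabd-8(17)-en-15-oic acid, (3R)-5-[(1R,3R,4aS,8aS)-3-acetoxy-5,5,8a-trimethyl-2-methylidenedecahydronaphthalen-1-yl]-3-methylpentanoic acid | C=C1[C@H](OC(C)=O)C[C@H]2C(C)(C)CCC[C@]2(C)[C@H]1CC[C@@H](C)CC(=O)O | target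

**Totals**
Total step count: 4. Longest linear sequence: 4 steps (1 → 4 → 6 → 7 → 10); 2 enters in step 1 as bought.

**Steps most likely to fail, with fallbacks**

Step 4 (the proposed new acetoxylation). Risks are poor selenium turnover, oxidation at C9, or drift to the primary C17 acetate. The fallback uses known chemistry, sets out from 7 and comes back at 10. Catalytic Riley oxidation (SeO2 0.3 equiv, t-BuOOH 2 equiv, CH2Cl2, 25 °C) gives the axial alcohol (13R)-7α-hydroxylabd-8(17)-en-15-oic acid F8. Acetylation of F8 (Ac2O, pyridine, DMAP, 25 °C, then aqueous NaHCO3 work-up and acidification) gives 10.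

Step 1 (mixed Kolbe coupling). Risks are relactonisation of the protonated γ-hydroxy acid back to 1 (recoverable) and statistical homocoupling. The fallback sets out from 2, uses 3 made from 1 as before, and comes back at 4. Silver-catalysed bromodecarboxylation of 2 (Ag(phen)2OTf cat., dibromoisocyanuric acid, 1,2-dichloroethane, 60 °C) gives methyl (S)-4-bromo-3-methylbutanoate F1. The salt 3 is then joined to F1 by metallaphotoredox decarboxylative alkylation ([Ir(dF(CF3)ppy)2(dtbbpy)]PF6, NiCl2(dme), 4,4′-dimethoxy-2,2′-bipyridine, K2CO3, MeCN–H2O, blue light) to give 4. The basic medium keeps the hydroxy carboxylate open, and cross-selectivity comes from the catalyst instead of from statistics.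

Step 2 (regiochemistry of the elimination). The risk is too much of the endocyclic 7-ene and 8(9)-ene isomers. The fallback sets out from 4 and comes back at 10; it makes the 7-ene isomer productive instead of discarding it.
- The dehydration is run as in step 2 and the isomer methyl (13R)-labd-7-en-15-oate F4 is collected.
- Schenck ene reaction of F4 (O2, tetraphenylporphyrin, visible light, CH2Cl2, 0 °C; singlet oxygen on the α face, hydrogen taken from C17) gives methyl (13R)-7α-hydroperoxylabd-8(17)-en-15-oate F5.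
- Reduction in the same flask with PPh3 gives methyl (13R)-7α-hydroxylabd-8(17)-en-15-oate F6.
- Ac2O, pyridine and DMAP give methyl (13R)-7α-acetoxylabd-8(17)-en-15-oate F7.
- Me3SnOH (1,2-dichloroethane, 70 °C) cleaves the unhindered methyl ester in preference to the hindered axial acetate and gives 10; this last selectivity is the weak point of the fallback.

**Further compounds**
F1 | step 1 | methyl (S)-4-bromo-3-methylbutanoate | BrC[C@@H](C)CC(=O)OC
F4 | step 2 | methyl (13R)-labd-7-en-15-oate | CC1=CC[C@H]2C(C)(C)CCC[C@]2(C)[C@H]1CC[C@@H](C)CC(=O)OC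
F5 | step 2 | methyl (13R)-7α-hydroperoxylabd-8(17)-en-15-oate | C=C1[C@H](OO)C[C@H]2C(C)(C)CCC[C@]2(C)[C@H]1CC[C@@H](C)CC(=O)OC
F6 | step 2 | methyl (13R)-7α-hydroxylabd-8(17)-en-15-oate | C=C1[C@H](O)C[C@H]2C(C)(C)CCC[C@]2(C)[C@H]1CC[C@@H](C)CC(=O)OC
F7 | step 2 | methyl (13R)-7α-acetoxylabd-8(17)-en-15-oate | C=C1[C@H](OC(C)=O)C[C@H]2C(C)(C)CCC[C@]2(C)[C@H]1CC[C@@H](C)CC(=O)OC
F8 | step 4 | (13R)-7α-hydroxylabd-8(17)-en-15-oic acid | C=C1[C@H](O)C[C@H]2C(C)(C)CCC[C@]2(C)[C@H]1CC[C@@H](C)CC(=O)O
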